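The ratio to follow is the end yield, the fraction of the charge found as product at 2.5 h, since the new flasks share catalyst and time and differ in their substrate charge.

| flask | substrate | free catalyst | remark | time |
|---|---|---|---|---|
| dusk | 0.46 M | 32 mM | run made earlier |  |
| noon | 0.73 M | 32 mM | run made earlier |  |
| autumn | 1.1 M | 32 mM | run made earlier |  |
| amber | 0.40 M | 32 mM |  | 2.5 h |
| teal | 0.80 M | 32 mM |  | 2.5 h |
| ochre | 1.5 M | 32 mM |  | 2.5 h |

| run | time / h | product / % | substrate / % |
|---|---|---|---|
| dusk | 0.667 | 32 | 4 |
| dusk | 1.33 | 37 | 4 |
| dusk | 2.00 | 41 | 0 |
| dusk | 2.50 | 48 | 2 |
| noon | 0.200 | 10 | 32 |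
| noon | 0.500 | 24 | 6 |
| noon | 1.00 | 34 | 1 |
| noon | 2.50 | 42 | 0 |
| autumn | 0.200 | 6 | 34 |
| autumn | 0.500 | 23 | 9 |
| autumn | 1.00 | 26 | 0 |
| autumn | 2.50 | 37 | 2 |

(readings scatter by 2 percentage points)

- "hardly changes" means that all values lie within two and a half points (for a concentration: within two and a half percent of the largest)

- [product] at the end for amber, teal, ochre, in this order
- how the row runs (rises all the way / falls, then rises / falls all the way / hardly changes / rises, then falls)

Does the substrate that remains explain the end yield? At dusk the last readings are 48% product and 2% substrate, so 50.0% of the charge stands in neither column. At autumn that share is 61.0%. The yield is therefore not what the substrate left over would suggest, and I need its dependence on charge.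

How fast does it fall? From dusk to autumn the charge grows by a factor 2.39 and the yield changes by a factor 0.771. I freeze the ratio of their logarithms as 0.299, the yield exponent: the percent of end yield lost per percent more charge, with free catalyst and time held as in these runs. It is a reading and carries the scatter of 2 percentage points. Noon was not used for it, and the exponent gives noon 41.8%, close to the 42% read there.

Does product still rise? My yields are 50.0% for amber, 40.7% for teal and 33.7% for ochre, which make 0.200 M, 0.326 M and 0.506 M. From amber to ochre the charge grows faster than the yield falls, so the row rises, with an apparent order of 0.701 in the charge.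

The forecast gives 0.19 M, 0.32 M and 0.49 M, and rises all the way, saying “absolute product still rises”. Its ochre stands lower than mine.

The flask gives 0.189 M, 0.328 M and 0.517 M, and the row rises all the way.

substrate + free catalyst ⇌ catalyst intermediate A (K = 0.207 /M, k = 0.0794 /M/s); catalyst intermediate A → catalyst intermediate B (k = 0.276 /s); catalyst intermediate B → free catalyst + product (k = 0.00644 /s); substrate ⇌ dormant form (K = 17.0, k = 0.00123 /s) At 2.50 h dormant form holds 50.8% of the charge in amber and 63.1% in ochre, a gain of 12 points, while product loses nearly the same, 13 points. From amber to ochre the exponent comes out at 0.240, lower than the 0.299 read earlier. Carried from teal's 41.0%, the 0.299 gives ochre 34.0%, and ochre stands at 34.5%.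

The runs come from a simulation on assumed constants, and the scatter is random.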